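**Plan**
- Retrosynthetically the tertiary hydroxyl on cyclopentane C2′ is tied back onto enol carbon C3 of the cyclohexadienone as a cis-fused dihydropyran, and the isopropenyl group is exchanged for an acetyl ketal.
- The pyran is then cut at three bonds (C4–CH2, CH2–C1′, O–C2′) to a 2-acyl-4-methyl-4-prenyl trione, formaldehyde and a 3-substituted 1-methylcyclopentene.
- The feature that allows this is the array enol O on C3, ring carbon C4, the exocyclic CH2, cyclopentane C1′–H and the cis C2′–O bond: a 1-oxadiene (O=C–C=CH2) laid on a trisubstituted ring alkene.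
- Forward: the cyclopentene (four steps from cyclopentenone) and the trione (three steps, carbocycle from methylphloroglucinol by dearomatisation) are joined with formaldehyde, which closes the pyran as the third ring. Ketal-to-isopropenyl conversion and hydroxide opening of the pyran finish the synthesis.
- Stereochemistry: C5′ from a copper-catalysed asymmetric conjugate addition; C1′ and C2′ from suprafacial cycloaddition anti to the C5′ substituent; C6 from a palladium-catalysed asymmetric dearomative prenylation.

Key step: step 8

Assumption: the methylidene trione may close through either carbonyl oxygen flanking the methylidene carbon; the adduct is drawn closed through the oxygen next to the acyl-bearing carbon, and the other isomer would give the same trione in the last step.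

**Route**

Step 1
Reactants: 1 cyclopent-2-en-1-one; 2 isopropenylmagnesium bromide
Product: 4 (S)-3-(prop-1-en-2-yl)cyclopent-1-en-1-yl trifluoromethanesulfonate, via bromomagnesium enolate 3 (not isolated)
Conditions: CuBr·SMe2 (5 mol %), Josiphos-type ferrocenyl diphosphine (6 mol %, antipode that gives 3S, assigned in a trial run), t-BuOMe, −78 °C; then Comins' reagent, THF, −78 → 0 °C
Reagents that add atoms: Comins' reagent, FC(F)(F)S(=O)(=O)N(c1ccc(Cl)cn1)S(=O)(=O)C(F)(F)F
Why: Copper-catalysed enantioselective 1,4-addition of a Grignard reagent to a cyclic enone should set C3 through the chiral diphosphine–copper complex, and the regiodefined magnesium enolate is O-triflated before it can equilibrate (conjugate addition–enolate trapping).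

Step 2
Reactants: 4 (S)-3-(prop-1-en-2-yl)cyclopent-1-en-1-yl trifluoromethanesulfonate
Product: 5 (S)-3-acetylcyclopent-1-en-1-yl trifluoromethanesulfonate
Conditions: O3, CH2Cl2/MeOH, −78 °C (Sudan Red end point); then Me2S, −78 → 0 °C
Reagents that add atoms: ozone, [O-][O+]=O
Why: Ozonolysis with reductive work-up should cleave the electron-rich 1,1-disubstituted alkene while the triflate-deactivated enol double bond is left alone; the cold neutral medium does not touch the stereocentre.

Step 3
Reactants: 5 (S)-3-acetylcyclopent-1-en-1-yl trifluoromethanesulfonate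
Product: 6 (S)-3-(2-methyl-1,3-dioxolan-2-yl)cyclopent-1-en-1-yl trifluoromethanesulfonate
Conditions: TMSOCH2CH2OTMS, TMSOTf (5 mol %), CH2Cl2, −78 → −30 °C; pyridine quench
Reagents that add atoms: 1,2-bis(trimethylsilyloxy)ethane, C[Si](C)(C)OCCO[Si](C)(C)C
Why: Noyori ketalisation runs aprotic and cold, so the ketone should be masked before its allylic α-hydrogen can enolise and racemise; 5 is used crude and at once.

Step 4
Reactants: 6 (S)-3-(2-methyl-1,3-dioxolan-2-yl)cyclopent-1-en-1-yl trifluoromethanesulfonate
Product: 7 (S)-2-methyl-2-(3-methylcyclopent-2-en-1-yl)-1,3-dioxolane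
Conditions: MeMgBr, Fe(acac)3 (5 mol %), THF/NMP, −30 → 0 °C
Reagents that add atoms: methylmagnesium bromide, C[Mg]Br
Why: Iron-catalysed Kumada-type coupling of alkenyl triflates with methyl Grignard is fast at low temperature and tolerates ketals, so OTf is replaced by methyl with the double bond fixed in place.

Step 5
Reactants: 8 2,4,6-trihydroxytoluene; 9 3-methylbutanoyl chloride
Product: 10 3-methyl-1-(2,4,6-trihydroxy-3-methylphenyl)butan-1-one
Conditions: AlCl3 (3.5 equiv), PhNO2, 0 → 50 °C; aqueous HCl work-up
Reagents that add atoms: none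
Why: Friedel–Crafts C-acylation of the electron-rich triol; the two free ring positions are equivalent, so a single mono-ketone is expected.

Step 6
Reactants: 11 3-methylbut-2-en-1-ol
Product: 12 methyl 3-methylbut-2-en-1-yl carbonate
Conditions: ClCO2Me, pyridine, CH2Cl2, 0 °C
Reagents that add atoms: methyl chloroformate, COC(=O)Cl
Why: Acylation of a primary allylic alcohol with a chloroformate gives the ionisable carbonate needed for palladium–allyl chemistry.

Step 7
Reactants: 10 3-methyl-1-(2,4,6-trihydroxy-3-methylphenyl)butan-1-one; 12 methyl 3-methylbut-2-en-1-yl carbonate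
Product: 13 (6S)-3,5-dihydroxy-6-methyl-2-(3-methylbutanoyl)-6-(3-methylbut-2-en-1-yl)cyclohexa-2,4-dien-1-one
Conditions: Pd2(dba)3·CHCl3 (2.5 mol %), DACH-phenyl Trost ligand (7.5 mol %, antipode that gives 6S, assigned in a trial run), THF, 0 °C → rt
Reagents that add atoms: none
Why: Palladium-catalysed asymmetric allylic dearomatisation (Tsuji–Trost type): the phenolate formed by the released methoxide should attack the unhindered CH2 terminus of the prenyl–Pd complex through its methyl-bearing carbon, the ligand pocket selecting one face of the planar nucleophile and so setting the quaternary centre, while reversible O-allylation funnels to C-alkylation.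

Step 8
Reactants: 13 (6S)-3,5-dihydroxy-6-methyl-2-(3-methylbutanoyl)-6-(3-methylbut-2-en-1-yl)cyclohexa-2,4-dien-1-one; 14 formaldehyde (as paraformaldehyde); 7 (S)-2-methyl-2-(3-methylcyclopent-2-en-1-yl)-1,3-dioxolane
Product: 16 ketal-masked cis-fused dihydropyran adduct (1S,3aS,7S,9aR)-hexahydrocyclopenta[b]chromen-6(7H)-one, via methylidene trione 15 (not isolated)
Conditions: (CH2O)n (3 equiv), 7 (2.5 equiv, excess recovered), ethylenediammonium diacetate (20 mol %), 4 Å MS, MeCN, 80 °C, sealed tube
Reagents that add atoms: none
Why: Knoevenagel condensation of the only free ring CH of 13 with formaldehyde should give the 2-methylidene-1,3-dione 15, an o-quinone-methide-like 1-oxadiene that 7 traps in an inverse-electron-demand oxa-Diels–Alder reaction (domino Knoevenagel/hetero-Diels–Alder of cyclic 1,3-dicarbonyls, aldehydes and alkenes). The dihydropyran closes in the cycloaddition itself, as a concerted but asynchronous [4+2] in which the CH2 terminus bonds first to the less substituted alkene carbon and the carbonyl oxygen then closes onto the developing tertiary centre. Suprafacial addition to the ring alkene makes the new C–C and C–O bonds cis (C9a and C3a), and approach anti to the bulky dioxolanyl-bearing allylic carbon puts the CH2 link trans to it, so both new stereocentres are controlled by the stereocentre of 7. Regiochemistry follows the polarisation of the trisubstituted alkene, whose methyl-bearing carbon takes the oxygen. Chemoselectivity rests on the ketal, which removes the second nucleophilic alkene, on the excess of 7 over the prenyl group of the trione, and on thermal reversal of any methylene-bis-trione back to 15. The buffered, water-scavenged medium should keep the dioxolane intact.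

Step 9
Reactants: 16 ketal-masked cis-fused dihydropyran adduct
Product: 17 methyl ketone (1S,3aS,7S,9aR)-1-acetyl-hexahydrocyclopenta[b]chromen-6(7H)-one
Conditions: PPTS (0.3 equiv), acetone/H2O 9:1, 45 °C
Reagents that add atoms: water, O
Why: Mild acid-catalysed ketal hydrolysis; PPTS is too weak to ionise the tertiary ether or cyclise the prenyl group, and the α-stereocentre already holds the more stable arrangement (acetyl trans to the CH2 link, on the convex face).

Step 10
Reactants: 17 methyl ketone
Product: 18 isopropenyl pyran (1S,3aS,7S,9aR)-1-(prop-1-en-2-yl)-hexahydrocyclopenta[b]chromen-6(7H)-one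
Conditions: Ph3PCH3Br (4 equiv), KOtBu (3.8 equiv), THF, 0 °C → rt; aqueous citric acid work-up
Reagents that add atoms: methyltriphenylphosphonium bromide, C[P+](c1ccccc1)(c1ccccc1)c1ccccc1.[Br-]
Why: Wittig methylenation; the first equivalent of ylide deprotonates the enol, whose delocalised anion shields the ring and acyl carbonyls, so only the methyl ketone should be olefinated.

Step 11
Reactants: 18 isopropenyl pyran
Product: 19 target trione (CNP0139230.1)
Conditions: LiOH (10 equiv), 1,4-dioxane/H2O, 90 °C; then cold 1 M HCl to pH 3–4, rapid extraction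
Reagents that add atoms: lithium hydroxide, [Li+].[OH-]
Why: Saponification of the vinylogous ester by addition–elimination at the ring carbon that carries the pyran oxygen; the alkyl C–O bond is not broken, so the tertiary carbinol keeps its configuration, and the trione stays as its stabilised enolate until acidification.

**Compound list**
1 | cyclopent-2-en-1-one | O=C1C=CCC1 | starting material
2 | isopropenylmagnesium bromide (prop-1-en-2-ylmagnesium bromide, ethereal solution) | C=C(C)[Mg]Br | starting material
3 | bromomagnesium (S)-3-(prop-1-en-2-yl)cyclopent-1-en-1-olate | C=C(C)[C@H]1CCC(O[Mg]Br)=C1 | intermediate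
4 | (S)-3-(prop-1-en-2-yl)cyclopent-1-en-1-yl trifluoromethanesulfonate | C=C(C)[C@H]1CCC(OS(=O)(=O)C(F)(F)F)=C1 | intermediate
5 | (S)-3-acetylcyclopent-1-en-1-yl trifluoromethanesulfonate | CC(=O)[C@H]1CCC(OS(=O)(=O)C(F)(F)F)=C1 | intermediate
6 | (S)-3-(2-methyl-1,3-dioxolan-2-yl)cyclopent-1-en-1-yl trifluoromethanesulfonate | CC1(OCCO1)[C@H]1CCC(OS(=O)(=O)C(F)(F)F)=C1 | intermediate
7 | (S)-2-methyl-2-(3-methylcyclopent-2-en-1-yl)-1,3-dioxolane | CC1(OCCO1)[C@H]1CCC(C)=C1 | intermediate
8 | 2,4,6-trihydroxytoluene (methylphloroglucinol) | Cc1c(O)cc(O)cc1O | starting material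
9 | 3-methylbutanoyl chloride (isovaleryl chloride) | CC(C)CC(=O)Cl | starting material
10 | 3-methyl-1-(2,4,6-trihydroxy-3-methylphenyl)butan-1-one | CC(C)CC(=O)c1c(O)cc(O)c(C)c1O | intermediate
11 | 3-methylbut-2-en-1-ol (prenol) | CC(C)=CCO | starting material
12 | methyl 3-methylbut-2-en-1-yl carbonate | CC(C)=CCOC(=O)OC | intermediate
13 | (6S)-3,5-dihydroxy-6-methyl-2-(3-methylbutanoyl)-6-(3-methylbut-2-en-1-yl)cyclohexa-2,4-dien-1-one (enol form of the trione) | C1=C(O)[C@](C)(CC=C(C)C)C(=O)C(C(=O)CC(C)C)=C1O | intermediate
14 | formaldehyde (used as paraformaldehyde) | C=O | starting material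
15 | 5-hydroxy-6-methyl-2-methylidene-4-(3-methylbutanoyl)-6-(3-methylbut-2-en-1-yl)cyclohex-4-ene-1,3-dione, quaternary carbon arranged as in 13 (6R by CIP in this tautomer) | C=C1C(=O)[C@](C)(CC=C(C)C)C(O)=C(C(=O)CC(C)C)C1=O | intermediate
16 | (1S,3aS,7S,9aR)-8-hydroxy-3a,7-dimethyl-5-(3-methylbutanoyl)-7-(3-methylbut-2-en-1-yl)-1-(2-methyl-1,3-dioxolan-2-yl)-1,2,3,3a,9,9a-hexahydrocyclopenta[b]chromen-6(7H)-one (cis ring fusion, dioxolanyl trans to C9) | CC3(OCCO3)[C@H]1CC[C@](C)(O2)[C@@H]1CC1=C(O)[C@](C)(CC=C(C)C)C(=O)C(C(=O)CC(C)C)=C12 | intermediate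
17 | (1S,3aS,7S,9aR)-1-acetyl-8-hydroxy-3a,7-dimethyl-5-(3-methylbutanoyl)-7-(3-methylbut-2-en-1-yl)-1,2,3,3a,9,9a-hexahydrocyclopenta[b]chromen-6(7H)-one | CC(=O)[C@H]1CC[C@](C)(O2)[C@@H]1CC1=C(O)[C@](C)(CC=C(C)C)C(=O)C(C(=O)CC(C)C)=C12 | intermediate
18 | (1S,3aS,7S,9aR)-8-hydroxy-3a,7-dimethyl-5-(3-methylbutanoyl)-7-(3-methylbut-2-en-1-yl)-1-(prop-1-en-2-yl)-1,2,3,3a,9,9a-hexahydrocyclopenta[b]chromen-6(7H)-one | C=C(C)[C@H]1CC[C@](C)(O2)[C@@H]1CC1=C(O)[C@](C)(CC=C(C)C)C(=O)C(C(=O)CC(C)C)=C12 | intermediate
19 | (6S)-3,5-dihydroxy-4-{[(1R,2S,5S)-2-hydroxy-2-methyl-5-(prop-1-en-2-yl)cyclopentyl]methyl}-6-methyl-2-(3-methylbutanoyl)-6-(3-methylbut-2-en-1-yl)cyclohexa-2,4-dien-1-one | C=C(C)[C@H]1CC[C@](C)(O)[C@@H]1CC1=C(O)[C@](C)(CC=C(C)C)C(=O)C(C(=O)CC(C)C)=C1O | target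

**Step count**
Total: 11 steps. Longest linear sequence: 8 steps (steps 1, 2, 3, 4, 8, 9, 10, 11 from cyclopent-2-en-1-one).

**Steps most likely to fail**

Step 7. The chiral Pd–prenyl complex may discriminate the two faces of the planar phenolate poorly, and alkylation at the unsubstituted ring carbon (which rearomatises) or double prenylation may compete with attack at the methyl-bearing carbon. Fallback, from 10 back to 13: classical dearomative C-alkylation of 10 with prenyl bromide and NaOMe in MeOH at 0 °C should give the racemic trione F1 after separation from aromatic by-products. The acidic trione is then resolved by fractional crystallisation of its salt with 1-phenylethylamine (one enantiomer, chosen to crystallise with 13); the salt of the (S)-acid, the 1-phenylethylammonium salt F2, is partitioned between dilute HCl and ether to release 13.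

Step 11. Hydroxide has to add to the vinylogous ester while the molecule is present as its enolate, so the opening may be slow; retro-Claisen loss of the acyl chain at the temperature needed, or reclosure of the pyran on acidification, could intervene. Fallback, from 18 to 19: aminolysis of the vinylogous ester with pyrrolidine (MeOH, 60 °C), a neutral nucleophile that should displace the tertiary alkoxide by addition–elimination, gives the ring-opened pyrrolidine enaminone F3. Brief treatment with 1 M HCl in THF at 0 °C → rt hydrolyses the vinylogous amide to 19.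

Step 1. Enantioselectivity may erode through uncatalysed background addition or 1,2-addition of the alkenyl Grignard reagent to the small enone, and triflation of the magnesium enolate may be incomplete. Fallback, from 1 back to 6: the same addition–triflation run with an achiral copper catalyst (CuI·2LiCl, THF, −78 °C; Comins' reagent) gives the racemic isopropenyl triflate F4. Ozonolysis as in step 2 gives the racemic ketone F5 and ketalisation as in step 3 the racemic ketal triflate F6. Its enantiomers are separated by preparative chromatography on a chiral stationary phase (SFC), and the (S)-enantiomer is 6.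

**Further compounds**
F1 | step 7 | racemic 3,5-dihydroxy-6-methyl-2-(3-methylbutanoyl)-6-(3-methylbut-2-en-1-yl)cyclohexa-2,4-dien-1-one | CC(C)CC(=O)C1=C(O)C=C(O)C(C)(CC=C(C)C)C1=O
F2 | step 7 | 1-phenylethylammonium salt of the (6S)-trione 13 (the structure does not show the hand of the amine) | CC(C)CC(=O)C1=C([O-])C=C(O)[C@](C)(CC=C(C)C)C1=O.CC([NH3+])c1ccccc1
F3 | step 11 | (6S)-5-hydroxy-4-{[(1R,2S,5S)-2-hydroxy-2-methyl-5-(prop-1-en-2-yl)cyclopentyl]methyl}-6-methyl-2-(3-methylbutanoyl)-6-(3-methylbut-2-en-1-yl)-3-(pyrrolidin-1-yl)cyclohexa-2,4-dien-1-one | C=C(C)[C@H]1CC[C@](C)(O)[C@@H]1CC1=C(O)[C@](C)(CC=C(C)C)C(=O)C(C(=O)CC(C)C)=C1N1CCCC1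
F4 | step 1 | racemic 3-(prop-1-en-2-yl)cyclopent-1-en-1-yl trifluoromethanesulfonate | C=C(C)C1CCC(OS(=O)(=O)C(F)(F)F)=C1
F5 | step 1 | racemic 3-acetylcyclopent-1-en-1-yl trifluoromethanesulfonate | CC(=O)C1CCC(OS(=O)(=O)C(F)(F)F)=C1
F6 | step 1 | racemic 3-(2-methyl-1,3-dioxolan-2-yl)cyclopent-1-en-1-yl trifluoromethanesulfonate | CC1(OCCO1)C1CCC(OS(=O)(=O)C(F)(F)F)=C1
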